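**Plan**

- Retrosynthesis: after unmasking the three hydroxyls, ring A (the 2,3-disubstituted indole) is cut at N1–C2 and C3–C3a, giving 2-iodoaniline and an internal alkyne that already carries ring B and both stereocentres.
- The alkyne is cut at the bond between the methine C1' and C3 of ring B (indole plus a cis-alkynyl epoxy alcohol). The epoxide goes back to a (Z)-enynol, and the enyne to a vinyl iodide and a terminal alkyne.
- Forward: the seven-carbon chain is joined by Sonogashira coupling, ring B (bought as indole) is attached by epoxide opening, and the pyrrole ring of ring A is closed last by Larock heteroannulation. All benzene rings are purchased.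
- Enabling feature: in ring A, C2 bears the branched methine C1' and C3 bears only the unbranched CH2CH2OH chain. The two alkyne carbons that become C2 and C3 therefore differ sharply in bulk, which is what lets the annulation be regioselective.
- Stereochemistry: Sharpless epoxidation of the (Z)-enynol with D-(−)-diethyl tartrate sets the (2R,3S) cis-epoxide. Indole attack with inversion at the propargylic carbon makes C1' (R in the target), and the untouched epoxide carbon becomes the carbinol C2' (S).

Key step: step 5

Remark: tert-butyl(but-3-yn-1-yloxy)dimethylsilane (the TBS ether of but-3-yn-1-ol) is taken as a purchased compound; otherwise one silylation of but-3-yn-1-ol (TBSCl, imidazole) supplies it.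

**Route**

Step 1
Reactants: 1 ethyl (Z)-3-iodoacrylate; 2 tert-butyl(but-3-yn-1-yloxy)dimethylsilane
Product: 3 ethyl (Z)-7-[(tert-butyldimethylsilyl)oxy]hept-2-en-4-ynoate
Conditions: Pd(PPh3)2Cl2 (2 mol%), CuI (4 mol%), Et3N, THF, 0 °C to rt
Reagents that add atoms: none
Why: Sonogashira coupling, in which insertion of zerovalent palladium into the vinyl C–I bond and the final reductive elimination both go with retention, so the (Z)-geometry of 1 should be carried into the enyne while the ester and silyl ether are untouched by the mild amine base.

Step 2
Reactants: 3 ethyl (Z)-7-[(tert-butyldimethylsilyl)oxy]hept-2-en-4-ynoate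
Product: 4 (Z)-7-[(tert-butyldimethylsilyl)oxy]hept-2-en-4-yn-1-ol
Conditions: i-Bu2AlH (2.3 equiv), CH2Cl2, −78 °C; aq. KNaC4H4O6 work-up
Reagents that add atoms: none
Why: Hydride reduction of a conjugated ester with i-Bu2AlH goes 1,2 to the allylic alcohol at low temperature and should leave the (Z)-alkene, the alkyne and the silyl ether unchanged.

Step 3
Reactants: 4 (Z)-7-[(tert-butyldimethylsilyl)oxy]hept-2-en-4-yn-1-ol
Product: 5 [(2R,3S)-3-[4-[(tert-butyldimethylsilyl)oxy]but-1-yn-1-yl]oxiran-2-yl]methanol (cis-epoxide)
Conditions: Ti(Oi-Pr)4 (0.2 equiv), D-(−)-diethyl tartrate [diethyl (2S,3S)-tartrate, 0.24 equiv], t-BuOOH (2 equiv, isooctane), 4 Å molecular sieves, CH2Cl2, −20 °C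
Reagents that add atoms: tert-butyl hydroperoxide, CC(C)(C)OO
Why: Sharpless asymmetric epoxidation, in which the complex formed from Ti(Oi-Pr)4 and the tartrate binds the allylic hydroxyl and the hydroperoxide and, with the (2S,3S)-tartrate, delivers oxygen to the alkene face that makes C2 R; oxygen transfer is syn-stereospecific, so the (Z)-alkene gives the cis-epoxide with C3 S, both new stereocentres being set by the ligand, and the alkyne is not attacked.

Step 4
Reactants: 5 [(2R,3S)-3-[4-[(tert-butyldimethylsilyl)oxy]but-1-yn-1-yl]oxiran-2-yl]methanol; 6 indole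
Product: 8 3-[(1S)-5-[(tert-butyldimethylsilyl)oxy]-1-[(4S)-2,2-dimethyl-1,3-dioxolan-4-yl]pent-2-yn-1-yl]-1H-indole, via diol 7 (not isolated)
Conditions: BF3·OEt2 (50 mol%), CH2Cl2, −78 to −40 °C (6 in twofold amount); then 2,2-dimethoxypropane (excess), −40 to 0 °C; Et3N quench
Reagents that add atoms: 2,2-dimethoxypropane, COC(C)(C)OC
Why: Friedel–Crafts alkylation of indole by the Lewis-acid-activated epoxide, in which C3 of indole should attack the propargylic epoxide carbon (activated by the triple bond, the other epoxide carbon being deactivated by the adjacent hydroxymethyl group) from the side opposite the C–O bond, so that this carbon is inverted and becomes C1' with the configuration of the target while the carbinol carbon C2' keeps its configuration, followed in the same flask by BF3-catalysed transacetalisation of the terminal 1,2-diol to the dioxolane, which spares the isolation of the polar, acid-sensitive diol and leaves no free hydroxyl for the palladium step.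

Step 5
Reactants: 8 3-[(1S)-5-[(tert-butyldimethylsilyl)oxy]-1-[(4S)-2,2-dimethyl-1,3-dioxolan-4-yl]pent-2-yn-1-yl]-1H-indole; 9 2-iodoaniline
Product: 10 3-[2-[(tert-butyldimethylsilyl)oxy]ethyl]-2-[(R)-[(4S)-2,2-dimethyl-1,3-dioxolan-4-yl](1H-indol-3-yl)methyl]-1H-indole
Conditions: Pd(OAc)2 (10 mol%), Na2CO3 (3 equiv), LiCl (1 equiv), degassed DMF, 100 °C (9 in 1.5-fold amount)
Reagents that add atoms: none
Why: Larock heteroannulation, the palladium-catalysed [3+2] union of an ortho-iodoaniline with an internal alkyne: Pd(OAc)2 is reduced in the flask to zerovalent palladium, which inserts into the C–I bond of 9, and the arylpalladium iodide adds syn across the triple bond of 8, forming C3–C3a. The pyrrole ring of ring A then closes when the aniline nitrogen displaces iodide on divalent palladium to give a six-membered azapalladacycle, from which C–N reductive elimination forms N1–C2 and returns zerovalent palladium. No stereocentre is created; C1' and the dioxolane carbon are carried through unchanged. The step needs regioselective insertion, with the aryl group bonding to the alkyne carbon that bears the unbranched CH2CH2OSi chain and palladium to the carbon that bears C1'; this is the normal sense because the larger substituent prefers the long C–Pd bond to the short new C–C bond, and here a primary carbon is set against a secondary carbon carrying an indolyl and a dioxolanyl group. The weak carbonate base is chosen so that the acidic propargylic C1'–H is not removed before annulation (which would give an allene and lose the configuration), and the N–H of ring B is not arylated without a stronger base and a ligand.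

Step 6
Reactants: 10 3-[2-[(tert-butyldimethylsilyl)oxy]ethyl]-2-[(R)-[(4S)-2,2-dimethyl-1,3-dioxolan-4-yl](1H-indol-3-yl)methyl]-1H-indole
Product: 12 colletotryptin A, via desilylated acetonide 11 (not isolated)
Conditions: CSA (0.2 equiv), MeOH, 0 °C to rt
Reagents that add atoms: none
Why: Acid-catalysed methanolysis, in which the primary silyl ether should be solvolysed first and the terminal dioxolane then transacetalised to methanol, while a catalytic sulfonic acid at room temperature is too weak to ionise the bis(indolyl)methine, so both stereocentres should survive.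

**Compound list**

1 | ethyl (Z)-3-iodoacrylate | CCOC(=O)/C=C\I | starting material
2 | tert-butyl(but-3-yn-1-yloxy)dimethylsilane | C#CCCO[Si](C)(C)C(C)(C)C | starting material
3 | ethyl (Z)-7-[(tert-butyldimethylsilyl)oxy]hept-2-en-4-ynoate | CCOC(=O)/C=C\C#CCCO[Si](C)(C)C(C)(C)C | intermediate
4 | (Z)-7-[(tert-butyldimethylsilyl)oxy]hept-2-en-4-yn-1-ol | OC/C=C\C#CCCO[Si](C)(C)C(C)(C)C | intermediate
5 | [(2R,3S)-3-[4-[(tert-butyldimethylsilyl)oxy]but-1-yn-1-yl]oxiran-2-yl]methanol | CC(C)(C)[Si](C)(C)OCCC#C[C@@H]1O[C@@H]1CO | intermediate
6 | indole | c1ccc2[nH]ccc2c1 | starting material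
7 | (2S,3S)-7-[(tert-butyldimethylsilyl)oxy]-3-(1H-indol-3-yl)hept-4-yne-1,2-diol (formed in the flask in step 4) | CC(C)(C)[Si](C)(C)OCCC#C[C@@H](c1c[nH]c2ccccc12)[C@H](O)CO | intermediate
8 | 3-[(1S)-5-[(tert-butyldimethylsilyl)oxy]-1-[(4S)-2,2-dimethyl-1,3-dioxolan-4-yl]pent-2-yn-1-yl]-1H-indole | CC(C)(C)[Si](C)(C)OCCC#C[C@@H](c1c[nH]c2ccccc12)[C@H]1COC(C)(C)O1 | intermediate
9 | 2-iodoaniline | Nc1ccccc1I | starting material
10 | 3-[2-[(tert-butyldimethylsilyl)oxy]ethyl]-2-[(R)-[(4S)-2,2-dimethyl-1,3-dioxolan-4-yl](1H-indol-3-yl)methyl]-1H-indole | CC(C)(C)[Si](C)(C)OCCc1c([C@@H](c2c[nH]c3ccccc23)[C@H]2COC(C)(C)O2)[nH]c2ccccc12 | intermediate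
11 | 2-[2-[(R)-[(4S)-2,2-dimethyl-1,3-dioxolan-4-yl](1H-indol-3-yl)methyl]-1H-indol-3-yl]ethan-1-ol (formed in the flask in step 6) | OCCc1c([C@@H](c2c[nH]c3ccccc23)[C@H]2COC(C)(C)O2)[nH]c2ccccc12 | intermediate
12 | colletotryptin A, (2S,3R)-3-[3-(2-hydroxyethyl)-1H-indol-2-yl]-3-(1H-indol-3-yl)propane-1,2-diol | OCCc1c([C@@H](c2c[nH]c3ccccc23)[C@H](O)CO)[nH]c2ccccc12 | target

**Count and risks**

Total steps: 6. Longest linear sequence: 6 steps (1 to 12).

Step 5. The alkyne insertion may not be regioselective enough (the aryl group adding to the carbon next to C1'). The base may also shift the propargylic hydrogen to give an allene and erase the C1' configuration, or the hindered alkyne may insert so slowly that the iodide is simply reduced. Fallback, setting out from 6 and returning at 11: ring A is bought as tryptophol instead of being built. Indole 6 is deprotonated with EtMgBr (THF, 0 °C) and the indolylmagnesium bromide adds through C3 to purchased (R)-2,2-dimethyl-1,3-dioxolane-4-carbaldehyde, giving (1H-indol-3-yl)[(4R)-2,2-dimethyl-1,3-dioxolan-4-yl]methanol F1 as a mixture of carbinol epimers. Catalytic Sc(OTf)3 in MeCN at 0 °C should ionise F1 to the 3-alkylideneindoleninium ion. Purchased tryptophol, 2-(1H-indol-3-yl)ethanol, captures this ion at its free C2 (the Friedel–Crafts route to 2,3'-bis(indolyl)methanes) to give 11 and its C1' epimer. The face of the cation is biased only by the neighbouring dioxolane, so the epimers would have to be separated. Compound 11 then needs only the acetonide methanolysis of step 6.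

Step 4. The epoxide may open with poor site selectivity or through a loosened, cation-like transition state that erodes the inversion. It may also rearrange by hydride shift or suffer SN2′ attack to an allene. During the ketalisation stage the Lewis acid may cleave the silyl ether or let acetone-derived cations alkylate the indole ring.

Step 3. Epoxidation of (Z)-allylic alcohols with Ti(Oi-Pr)4 and a tartrate is slow and usually less enantioselective than that of (E)-isomers, so the enantiomeric purity fixed here, which is never raised later, may be insufficient. Fallback, setting out from 4 and returning at 5: 4 is benzoylated (BzCl, pyridine, CH2Cl2) to (Z)-7-[(tert-butyldimethylsilyl)oxy]hept-2-en-4-yn-1-yl benzoate F2. Shi epoxidation follows, with the oxazolidinone-bearing ketone developed for cis-olefins (conjugated cis-enynes are good substrates): KHSO5 (as 2KHSO5·KHSO4·K2SO4), K2CO3, MeCN/dimethoxymethane/H2O, −10 °C. The ketone enantiomer that delivers the (2R,3S) epoxide is used, which should give [(2R,3S)-3-[4-[(tert-butyldimethylsilyl)oxy]but-1-yn-1-yl]oxiran-2-yl]methyl benzoate F3. i-Bu2AlH at −78 °C removes the benzoate reductively, avoiding Payne rearrangement, to give 5.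

**Further compounds**

F1 | step 5 | (1H-indol-3-yl)[(4R)-2,2-dimethyl-1,3-dioxolan-4-yl]methanol (both carbinol epimers) | OC(c1c[nH]c2ccccc12)[C@H]1COC(C)(C)O1
F2 | step 3 | (Z)-7-[(tert-butyldimethylsilyl)oxy]hept-2-en-4-yn-1-yl benzoate | O=C(OC/C=C\C#CCCO[Si](C)(C)C(C)(C)C)c1ccccc1
F3 | step 3 | [(2R,3S)-3-[4-[(tert-butyldimethylsilyl)oxy]but-1-yn-1-yl]oxiran-2-yl]methyl benzoate | CC(C)(C)[Si](C)(C)OCCC#C[C@@H]1O[C@@H]1COC(=O)c1ccccc1
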